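The earlier runs and the new flask are simulated for substances that don't exist.

In a one-step world, starting material and partner trade one for one into target and released group, the trade runs both ways, and the curve of target climbs to a level and stays there. So we read that level off the gamma run, which is the asked flask followed so far, and ask what it is worth.

| flask | starting material | partner | temperature | remark | time |
|---|---|---|---|---|---|
| gamma | 0.10 M | 1 equiv | −20 °C | the very flask that is asked about, followed so far |  |
| alpha | 0.15 M | 1 equiv | −14 °C | run made earlier |  |
| flask | 0.10 M | 1.00 equiv | −20 °C |  | 3.0 d |

- gamma (time / h: target / %): 8.00: 57; 15.0: 68; 25.0: 77; 30.0: 75; 40.0: 77; 50.0: 75; 60.0: 78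
- alpha (time / h: target / %): 0.500: 19; 1.50: 41; 3.00: 56; 5.00: 69; 6.00: 73; 8.00: 70; 10.0: 76

(scatter of a reading: 2 percentage points)

- east: at 3.0 d take out 90% of the target then present, then wait 20 h
- north-west: change nothing and wait 20 h more
- south: at 3.0 d add partner, 50.0% of the amount charged, then wait 20 h
- north-east: at 3.0 d raise the temperature by 20 K, then wait 20 h

* target, in percent of the starting material first charged, at 3.0 d
* what to do for the largest gain in target; "none" if nothing gains more than 2 percentage points (east / north-west / south / north-east / none)
* target present, with what was taken out counted in, in percent of the starting material first charged, after east
* target present, with what was taken out counted in, in percent of the starting material first charged, after north-east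

- what is said of released group includes crystals
- crystals is a solid; its amount is given per volume of the solution
- removed target is counted in
- steps thought possible: partner -> decomposition product; crystals <-> released group; starting material + partner <-> target + released group; partner <-> dormant form
- additions bring no volume worth counting

The chord to the first gamma reading climbs at 0.0713 h⁻¹ of the charge. From 25.0 h on the readings show no trend, so we replace the curve there by its mean, 76.4%, with an error of 0.89 percentage points. Between the first two readings the gap to that level halves in about 5.80 h, which is the knee. The time 3.0 d is 12.4 such half-lives, so our "now" is the mean.

With y the target share and s the share unconverted, both equal charges give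

Q = y·y / (s·s) = 10.5

This ratio of target times released group over starting material times partner, with everything uncharged into target counted as partner, is the level quotient, an apparent equilibrium constant. The error of the mean moves it by 1.04. With extra partner x,

y·y = Q·s·(s + x)

South then ends at 88.1%, a gain of 12 points. East, with released group staying, ends at 87.5%, and 20 h at our half-life brings it to 86.5%. South has the richer partner pool and the higher end, so we choose south. North-east we leave without a number of our own, since Q was read at the temperature of the gamma run and neither run stands 20 K above it.

The forecast, holding that “this is a true equilibrium”, gave 76.5%, south, 85% and 75%. The flask gives 78.3%, south with a gain of 12 points, 86.1% and 72.1%.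

    partner → decomposition product (k = 5.60 × 10⁻⁶ min⁻¹, Ea = 100 kJ mol⁻¹)
    crystals ⇌ released group, rate k2*(cs2 - [released group]) while solid is left; crystals form when [released group] > cs2 (solubility = 0.0820 M, k = 2.00 min⁻¹)
    starting material + partner ⇌ target + released group (K = 20.0, k = 0.0490 M⁻¹ min⁻¹, Ea = 49.0 kJ mol⁻¹, ΔH = −8.00 kJ mol⁻¹)
    partner ⇌ dormant form (K = 0.510, k = 0.0290 min⁻¹, Ea = 73.0 kJ mol⁻¹, ΔH = 20.0 kJ mol⁻¹)
    (constants at −20 °C)

In this flask partner and dormant form relax with a half-life of 0.135 h, faster than the 5.40 h of the trade, and that is short against 3.0 d. Q counts those two forms together, and its south gain of 12 points stands beside the flask's 12 points. On the neighbour charged with 0.400 equiv of partner, x = −0.600, and the same line gives 37.8%. The computed neighbour stands at 38.1%.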